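A small charge of free enzyme, 0.02 mol% on starting material at 20 mM, worked through 0.950 equiv of second substrate in the red run. On my list of suspects, free enzyme binds starting material to the first complex, which gives off first product and leaves loaded enzyme; loaded enzyme binds second substrate to the second complex, which gives off target and returns free enzyme.

red run (percent of the starting material charged)

| time / h | target / % | starting material / % |
|---|---|---|
| 0.417 | 4 | 94 |
| 0.833 | 9 | 91 |
| 1.33 | 14 | 85 |
| 1.50 | 14 | 84 |
| 2.00 | 22 | 80 |
| 2.50 | 28 | 76 |
| 3.00 | 32 | 70 |

(scatter of a reading: 2 percentage points)

1. factor on the rate of making target when 20% of the starting material are converted if second substrate is charged twice over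
2. factor on the rate when 20% of the starting material are converted if free enzyme is charged at 0.004 mol% instead

Within the scatter of 2 percentage points the target rose along a straight line, so I integrated a constant rate: the fraction of the charge made is time over the draining time, the time the whole charge would take at the pace read, 9.38 h. The reading at 0.833 h gave 9.26 h.

That made a ladder. Fastest, one turn of the cycle per enzyme took 6.75 s. Next, the flask reached 20% conversion in 1.88 h, far longer, so I took the enzyme forms as steady throughout. Slowest, second substrate, the limiting reagent, would last 8.91 h at that pace.

Steady forms stretch the draining time in inverse proportion to the catalyst, to 46.9 h at 0.004 mol%, so I reckoned a rate factor of 0.200. The straight line made me expect a factor close to one for more second substrate. The forecast gave 1.08 (1 to 1.4) and 0.2 (0.18 to 0.22), noting “The rate barely notices either”.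

The flask gave 1.02 and 0.200.

    second complex → free enzyme + target (k = 36.0 min⁻¹)
    starting material + free enzyme ⇌ first complex (K = 25.0 M⁻¹, k = 830 M⁻¹ min⁻¹)
    second substrate + loaded enzyme ⇌ second complex (K = 980 M⁻¹, k = 28000 M⁻¹ min⁻¹)
    first complex → loaded enzyme + first product (k = 240 min⁻¹)

At 1.50 h, free enzyme, the resting state, held 69.5% of the catalyst and the second complex 23.6%. The draining time put 20% conversion at 1.88 h, and the flask reached it at 1.87 h. In the flask with twice the second substrate, the time to that mark is 0.982 of this one, or 1.84 h, and scaled by the same factor the draining time I read comes to 9.21 h for that flask.

The runs were computed for an exercise, noise included.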